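The product appears once per round of the catalyst, so in a steady round the rate of making product is the catalyst charged divided by the time one round takes.

    substrate + free catalyst → catalyst intermediate A (k1 = 2.6 M⁻¹ s⁻¹)
    coupling partner + catalyst intermediate A ⇌ catalyst intermediate B (K2 = 2.1 M⁻¹, k2 = 0.69 M⁻¹ s⁻¹)
    catalyst intermediate B ⇌ by-product + catalyst intermediate C (K3 = 30 M, k3 = 8.9 s⁻¹)
    catalyst intermediate C → free catalyst + product (k4 = 0.65 s⁻¹)
    free catalyst + added ligand ⇌ idle complex, settled at all times (K5 = 250 M⁻¹)

substrate 0.60 M; coupling partner 0.600 M; free catalyst 30 mM; added ligand 22 mM

1. apparent order in coupling partner when 30% of the substrate are converted (percent change of the rate of making product for one percent more coupling partner charged)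
2. apparent order in free catalyst when 30% of the substrate are converted (percent change of the rate of making product for one percent more free catalyst charged)

By the mark of 30% conversion, each catalyst has taken up substrate about 6.00 times. My own reckoning therefore takes a steady round at that mark, counts steps 2 and 3 forward, and takes substrate and coupling partner each down by 0.180 M. The wait for substrate is then 0.916 s, the wait for coupling partner 3.45 s, and steps 3 and 4 together take 1.65 s. The balance with added ligand stretches the stay as free catalyst or idle complex, and solving the ligand balance together with the round gives a ligand factor of 4.10. The sum is 8.85 s: the round time, the mean time one catalyst needs for one turnover, or the inverse of the turnover frequency.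

The first way to the order in coupling partner takes the share of the round spent waiting for it and multiplies by charged over remaining partner, which gives 0.557. The second way solves the round anew with one percent more partner charged. The round time falls to 8.80 s, an order of 0.644. The two part, and the first way cheats: it holds free ligand still, while a shorter partner wait leaves more catalyst to take up ligand, so the ligand factor shrinks too and the order is higher than the share says. I commit to the second number. The same re-solving with one percent more catalyst gives 8.84 s and an order of 1.16.

The forecast gives 0.63 in coupling partner, a little below mine, and 1.16 in free catalyst, holding that “extra catalyst goes disproportionately into the active cycle”.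

The simulation gives 0.62 in coupling partner and 1.2 in free catalyst, so in this flask extra catalyst raises the rate more than extra partner does. Catalyst charged over round time gives 0.00339 M s⁻¹ against a read 0.00339 M s⁻¹. Taking away the tying up of free catalyst as idle complex removes the ligand factor and shortens the round to 6.02 s, a rate multiple of 1.47. The simulated run without that tying up goes at 1.48 times the actual rate, and its order in free catalyst is 1.0.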